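Count what is left.

    starting material + catalyst intermediate B ⇌ catalyst intermediate C (K1 = 8100 M⁻¹, k1 = 16000 M⁻¹ s⁻¹)
    catalyst intermediate A ⇌ by-product + catalyst intermediate B (K2 = 3.9 × 10⁻⁴ M, k2 = 22 s⁻¹)
    partner + precatalyst → free catalyst + spent reagent (k3 = 32 M⁻¹ s⁻¹)
    partner + free catalyst → catalyst intermediate A (k4 = 28000 M⁻¹ s⁻¹)
    catalyst intermediate C → free catalyst + target (k5 = 3.8 s⁻¹)

starting material 0.20 mM; partner 0.120 mM; precatalyst 4.0 µM

1. the form that holds most of the catalyst when 10 % of the starting material are converted (catalyst intermediate B / catalyst intermediate A / precatalyst / free catalyst / catalyst intermediate C)
2. its share of the catalyst then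

We begin with activation by itself. With [partner] held at its charge, this step is pseudo-first-order:

activation constant = 32 M⁻¹ s⁻¹ × 0.120 mM = 0.00384 s⁻¹

This activation constant, the fraction of the precatalyst released per second, is what we carry. The fraction left after time t is exp(−activation constant × t), but activation by itself gives no t, only a time scale of 260 s.

So we add the round. Its waits are free catalyst on partner, catalyst intermediate A splitting, catalyst intermediate B on starting material, catalyst intermediate C going on, and the extra wait from C falling back. We leave aside the return of by-product:

round time = 0.298 s + 0.0455 s + 0.312 s + 0.263 s + 0.162 s = 1.08 s

The round is much faster than activation, so we count released catalyst as working at once. Released catalyst then grows in proportion to t and target in proportion to t². Reaching 0.0200 mM of target gives: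

t = √(2 × target × round time / (precatalyst charge × activation constant)) = 53.1 s

fraction left = 81.6 %

Last comes the fall of [partner]. That much target takes 16.7 % of the partner charge. Since target grows as t², the mean loss over the stretch is a third of this:

mean activation constant = 0.00363 s⁻¹

t = 54.6 s

fraction left = 82.0 %

This addition moves the number by 0.40 percentage points. We commit to precatalyst at 82.0 %, more than half.

The forecast also names precatalyst, at 81 %, within 78 % to 84 %, which is 1 point below our figure. Its grounds begin: “Activation is slow”.

The starting material reaches 10 % conversion at 57.7 s. At that conversion the flask holds 81.3 % of its catalyst as precatalyst, inside the forecast's range, with catalyst intermediate B at 8.05 %. At that time the mean activation constant leaves 81.1 %. In the flask with twice the precatalyst, our t² law puts the same target at 40.8 s. By the same reckoning, released catalyst there comes to 1.46 times that of the first flask, and the rate in that flask is 1.44 times the first.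

The constants used here are assumed.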